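**Strategy.** The γ-butyrolactone (O1–C2(=O)–C3–C4–C5) sits next to the carbinol C1′, so O1/C2 and the C1′ oxygen are read as a cyclic carbonate of a 1,2-diol. The key step lets a two-carbon acceptor (phenyl vinyl sulfone) enter between C5 and C2. Hydrogen-atom transfer to an exocyclic enol carbonate, made from (S)-but-3-yn-2-ol and CO2, gives the C5 radical, which forms C4–C5 anti to the ring methyl. The resulting carbanion attacks the carbonate carbonyl and forms C2–C3, turning the dioxolanone into the lactone. The released carbinol is oxidised to a methyl ketone, alkylated with the furan-bearing allylic bromide and reduced (CBS) to set C1′.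

Key step: step 2

Numbering used: lactone O1, C2 (C=O), C3, C4, C5 (quaternary, methyl-bearing); side chain C1′ (carbinol) to C11′ (CH2 on the furan). The target is (5S,1′R,6′S,4′E,8′E).

Remark on the chemistry: lactone 5 is carried as the mixture of C3 epimers (sulfonyl-bearing carbon), because this centre is removed in step 3; its SMILES leaves C3 undefined.

**Route**

Step 1
Reactants: 1 (S)-but-3-yn-2-ol; 2 carbon dioxide
Product: 3 (S)-4-methyl-5-methylidene-1,3-dioxolan-2-one
Conditions: AgOAc (10 mol %), DBU (1 equiv), CO2 (1 MPa), toluene, rt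
Reagents that add atoms: none
Why: Silver-catalysed carboxylative cyclisation of a propargylic alcohol, in which the carbonate anion adds 5-exo-dig to the Ag-activated alkyne and protodemetalation gives the exocyclic enol carbonate, the carbinol centre (no bond to it is broken) staying S.

Step 2
Reactants: 3 (S)-4-methyl-5-methylidene-1,3-dioxolan-2-one; 4 phenyl vinyl sulfone
Product: 5 (5S)-5-[(1S)-1-hydroxyethyl]-5-methyl-3-(phenylsulfonyl)oxolan-2-one (C3 epimers)
Conditions: Fe(acac)3 (20 mol %), Ph(i-PrO)SiH2 (2 equiv), THF, 40 °C; then 1 M HCl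
Reagents that add atoms: none
Why: Proposed new method: Fe–H hydrogen-atom transfer to the exocyclic C=CH2 of 3 should give the tertiary α-oxy radical at the future lactone C5, which adds to the β-carbon of 4 (C4–C5 bond); Fe(II) then reduces the α-sulfonyl radical to the carbanion, which attacks the carbonate carbonyl and expels the secondary alkoxide (C2–C3 bond), the alkoxide regenerating Fe–H with the silane and being freed on work-up. The closest known reactions are the Fe-catalysed reductive olefin coupling (MHAT–Giese) of heteroatom-substituted donor olefins with vinyl sulfones, HAT-initiated radical–polar crossover annulations that end in an aldol step, and the Claisen-type C-acylation of sulfonyl carbanions by carbonates; the acyl-transfer termination is the new element. The lactone closes by 5-exo-trig acyl substitution through a 2,7-dioxabicyclo[2.2.1]heptane tetrahedral intermediate, whose collapse opens the dioxolanone. The quaternary C5 is controlled by the ring methyl of 3: the acceptor should add anti to it, which makes C5 S, while C3 forms without control and is erased in step 3. The step needs HAT to the electron-rich 1,1-disubstituted enol carbonate rather than to the electron-poor sulfone, and crossover before the adduct radical is quenched, which polarity matching and the aprotic medium should secure.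

Step 3
Reactants: 5 (5S)-5-[(1S)-1-hydroxyethyl]-5-methyl-3-(phenylsulfonyl)oxolan-2-one
Product: 6 (S)-5-[(S)-1-hydroxyethyl]-5-methyloxolan-2-one
Conditions: SmI2 (2.5 equiv), THF/MeOH, −78 °C
Reagents that add atoms: none
Why: Reductive desulfonylation of an α-sulfonyl lactone by single-electron transfer gives the samarium enolate, which methanol protonates, removing the activating group and the uncontrolled C3 centre; any diastereomer from cis addition in step 2 is separated here, since it would become the enantiomer of 7.

Step 4
Reactants: 6 (S)-5-[(S)-1-hydroxyethyl]-5-methyloxolan-2-one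
Product: 7 (S)-5-acetyl-5-methyloxolan-2-one
Conditions: Dess–Martin periodinane, CH2Cl2, rt
Reagents that add atoms: none
Why: Dess–Martin oxidation of the secondary alcohol should give the methyl ketone without touching the quaternary C5 or the lactone, deliberately erasing the carbinol centre that steered step 2 because it has the wrong relative configuration for the target.

Step 5
Reactants: 8 3-bromofuran; 9 5-bromo-2-methylpent-2-ene
Product: 11 perillene [3-(4-methylpent-3-en-1-yl)furan], via Grignard reagent 10 (not isolated)
Conditions: 9, Mg, THF, rt; then 8, Ni(dppp)Cl2 (2 mol %), Et2O/THF, 0 °C to rt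
Reagents that add atoms: none
Why: Kumada coupling, in which the Grignard reagent made in situ couples at the C–Br bond of 3-bromofuran under Ni(dppp)Cl2 catalysis, a standard entry to 3-alkylfurans.

Step 6
Reactants: 11 perillene
Product: 12 (E)-5-(furan-3-yl)-2-methylpent-2-en-1-ol
Conditions: SeO2 (0.3 equiv), t-BuOOH (2 equiv), salicylic acid (cat.), CH2Cl2, rt
Reagents that add atoms: selenium dioxide, O=[Se]=O (oxygen carrier, reoxidised by tert-butyl hydroperoxide, CC(C)(C)OO)
Why: SeO2/t-BuOOH allylic oxidation (ene reaction then [2,3]-shift) attacks the E-methyl group at the more substituted alkene terminus and so should give the (E)-allylic alcohol selectively.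

Step 7
Reactants: 12 (E)-5-(furan-3-yl)-2-methylpent-2-en-1-ol
Product: 13 3-[(E)-5-iodo-4-methylpent-3-en-1-yl]furan
Conditions: PPh3, I2, imidazole, CH2Cl2, 0 °C
Reagents that add atoms: iodine, II
Why: Appel-type iodination converts the primary allylic alcohol into the iodide by SN2 displacement of the oxyphosphonium group, without allylic transposition at 0 °C.

Step 8
Reactants: 14 (R)-4-benzyloxazolidin-2-one; 15 methoxyacetyl chloride
Product: 16 (R)-4-benzyl-3-(2-methoxyacetyl)oxazolidin-2-one
Conditions: n-BuLi, THF, −78 °C; then 15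
Reagents that add atoms: none
Why: N-acylation of the lithiated Evans oxazolidinone with the acid chloride.

Step 9
Reactants: 16 (R)-4-benzyl-3-(2-methoxyacetyl)oxazolidin-2-one; 13 3-[(E)-5-iodo-4-methylpent-3-en-1-yl]furan
Product: 17 (R)-4-benzyl-3-[(2S,4E)-7-(furan-3-yl)-2-methoxy-4-methylhept-4-enoyl]oxazolidin-2-one
Conditions: NaHMDS, THF, −78 °C; then 13, −78 to −45 °C
Reagents that add atoms: none
Why: Evans-type glycolate alkylation, in which the Z-configured, sodium-chelated enolate is alkylated by the allylic iodide on the face opposite the benzyl group, setting the methoxy-bearing carbon as S.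

Step 10
Reactants: 17 (R)-4-benzyl-3-[(2S,4E)-7-(furan-3-yl)-2-methoxy-4-methylhept-4-enoyl]oxazolidin-2-one
Product: 18 (2S,4E)-7-(furan-3-yl)-2-methoxy-4-methylhept-4-en-1-ol
Conditions: LiBH4, MeOH (1 equiv), Et2O/THF, 0 °C
Reagents that add atoms: none
Why: Reductive removal of the auxiliary with LiBH4 (hydride attack at the exocyclic imide carbonyl) should give the primary alcohol without epimerisation and return the oxazolidinone.

Step 11
Reactants: 18 (2S,4E)-7-(furan-3-yl)-2-methoxy-4-methylhept-4-en-1-ol; 19 ethyl 2-(triphenyl-λ5-phosphanylidene)propanoate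
Product: 21 ethyl (2E,4S,6E)-9-(furan-3-yl)-4-methoxy-2,6-dimethylnona-2,6-dienoate, via aldehyde 20 (not isolated)
Conditions: Dess–Martin periodinane, NaHCO3, CH2Cl2, 0 °C to rt; then 19, rt
Reagents that add atoms: none
Why: Dess–Martin oxidation followed in the same flask by Wittig olefination with the stabilised α-methyl ylide should give the (E)-enoate, the α-methoxy aldehyde being consumed before it can epimerise.

Step 12
Reactants: 21 ethyl (2E,4S,6E)-9-(furan-3-yl)-4-methoxy-2,6-dimethylnona-2,6-dienoate
Product: 22 (2E,4S,6E)-9-(furan-3-yl)-4-methoxy-2,6-dimethylnona-2,6-dien-1-ol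
Conditions: DIBAL-H (2.2 equiv), CH2Cl2, −78 °C; Rochelle salt work-up
Reagents that add atoms: none
Why: DIBAL-H 1,2-reduction of the enoate to the allylic alcohol at −78 °C leaves both alkenes and the furan untouched.

Step 13
Reactants: 22 (2E,4S,6E)-9-(furan-3-yl)-4-methoxy-2,6-dimethylnona-2,6-dien-1-ol
Product: 23 3-[(3E,6S,7E)-9-bromo-6-methoxy-4,8-dimethylnona-3,7-dien-1-yl]furan
Conditions: CBr4, PPh3, 2,6-lutidine, CH2Cl2, 0 °C
Reagents that add atoms: carbon tetrabromide, BrC(Br)(Br)Br
Why: Appel bromination of the primary allylic alcohol gives the allylic bromide by SN2 with retention of alkene geometry, lutidine buffering the acid-sensitive furan.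

Step 14
Reactants: 7 (S)-5-acetyl-5-methyloxolan-2-one; 23 3-[(3E,6S,7E)-9-bromo-6-methoxy-4,8-dimethylnona-3,7-dien-1-yl]furan
Product: 24 (5S)-5-[(4E,6S,8E)-11-(furan-3-yl)-6-methoxy-4,8-dimethylundeca-4,8-dienoyl]-5-methyloxolan-2-one
Conditions: LDA, THF, −78 °C; then 23, DMPU, −78 to −40 °C
Reagents that add atoms: none
Why: Kinetic lithium enolate alkylation, in which LDA deprotonates the ketone methyl group (its only enolisable position and more acidic than the lactone α-CH2) and the enolate displaces the primary allylic bromide by SN2, joining the two halves.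

Step 15
Reactants: 24 (5S)-5-[(4E,6S,8E)-11-(furan-3-yl)-6-methoxy-4,8-dimethylundeca-4,8-dienoyl]-5-methyloxolan-2-one
Product: 25 (5S)-5-[(1R,4E,6S,8E)-11-(furan-3-yl)-1-hydroxy-6-methoxy-4,8-dimethylundeca-4,8-dien-1-yl]-5-methyloxolan-2-one (target)
Conditions: (S)-2-methyl-CBS-oxazaborolidine (0.5 equiv), catecholborane, toluene, −78 °C
Reagents that add atoms: none
Why: Corey–Bakshi–Shibata reduction, in which the (S)-oxazaborolidine should treat the quaternary lactone carbon as the large group and deliver hydride to the face that gives the (1′R)-carbinol (the sense found for aryl and tert-alkyl ketones), while catecholborane spares the alkenes, furan and lactone.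

**Compound list**

1 | (S)-but-3-yn-2-ol | C[C@H](O)C#C | starting material
2 | carbon dioxide | O=C=O | starting material
3 | (S)-4-methyl-5-methylidene-1,3-dioxolan-2-one | C[C@@H]1OC(=O)OC1=C | intermediate
4 | phenyl vinyl sulfone | C=CS(=O)(=O)c1ccccc1 | starting material
5 | (5S)-5-[(1S)-1-hydroxyethyl]-5-methyl-3-(phenylsulfonyl)oxolan-2-one (C3 epimers) | C[C@H](O)[C@]1(C)CC(S(=O)(=O)c2ccccc2)C(=O)O1 | intermediate
6 | (S)-5-[(S)-1-hydroxyethyl]-5-methyloxolan-2-one | C[C@H](O)[C@]1(C)CCC(=O)O1 | intermediate
7 | (S)-5-acetyl-5-methyloxolan-2-one | CC(=O)[C@]1(C)CCC(=O)O1 | intermediate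
8 | 3-bromofuran | Brc1ccoc1 | starting material
9 | 5-bromo-2-methylpent-2-ene | CC(C)=CCCBr | starting material
10 | (4-methylpent-3-en-1-yl)magnesium bromide | CC(C)=CCC[Mg]Br | intermediate
11 | perillene, 3-(4-methylpent-3-en-1-yl)furan | CC(C)=CCCc1ccoc1 | intermediate
12 | (E)-5-(furan-3-yl)-2-methylpent-2-en-1-ol | OC/C(C)=C/CCc1ccoc1 | intermediate
13 | 3-[(E)-5-iodo-4-methylpent-3-en-1-yl]furan | IC/C(C)=C/CCc1ccoc1 | intermediate
14 | (R)-4-benzyloxazolidin-2-one | O=C1N[C@H](Cc2ccccc2)CO1 | starting material
15 | methoxyacetyl chloride | COCC(Cl)=O | starting material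
16 | (R)-4-benzyl-3-(2-methoxyacetyl)oxazolidin-2-one | COCC(=O)N1[C@H](Cc2ccccc2)COC1=O | intermediate
17 | (R)-4-benzyl-3-[(2S,4E)-7-(furan-3-yl)-2-methoxy-4-methylhept-4-enoyl]oxazolidin-2-one | CO[C@@H](C/C(C)=C/CCc1ccoc1)C(=O)N1[C@H](Cc2ccccc2)COC1=O | intermediate
18 | (2S,4E)-7-(furan-3-yl)-2-methoxy-4-methylhept-4-en-1-ol | CO[C@H](CO)C/C(C)=C/CCc1ccoc1 | intermediate
19 | ethyl 2-(triphenyl-λ5-phosphanylidene)propanoate | CCOC(=O)C(C)=P(c1ccccc1)(c1ccccc1)c1ccccc1 | starting material
20 | (2S,4E)-7-(furan-3-yl)-2-methoxy-4-methylhept-4-enal | CO[C@H](C=O)C/C(C)=C/CCc1ccoc1 | intermediate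
21 | ethyl (2E,4S,6E)-9-(furan-3-yl)-4-methoxy-2,6-dimethylnona-2,6-dienoate | CO[C@H](/C=C(\C)C(=O)OCC)C/C(C)=C/CCc1ccoc1 | intermediate
22 | (2E,4S,6E)-9-(furan-3-yl)-4-methoxy-2,6-dimethylnona-2,6-dien-1-ol | CO[C@H](/C=C(\C)CO)C/C(C)=C/CCc1ccoc1 | intermediate
23 | 3-[(3E,6S,7E)-9-bromo-6-methoxy-4,8-dimethylnona-3,7-dien-1-yl]furan | CO[C@H](/C=C(\C)CBr)C/C(C)=C/CCc1ccoc1 | intermediate
24 | (5S)-5-[(4E,6S,8E)-11-(furan-3-yl)-6-methoxy-4,8-dimethylundeca-4,8-dienoyl]-5-methyloxolan-2-one | CO[C@H](/C=C(\C)CCC(=O)[C@]1(C)CCC(=O)O1)C/C(C)=C/CCc1ccoc1 | intermediate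
25 | (5S)-5-[(1R,4E,6S,8E)-11-(furan-3-yl)-1-hydroxy-6-methoxy-4,8-dimethylundeca-4,8-dien-1-yl]-5-methyloxolan-2-one | CO[C@H](/C=C(\C)CC[C@@H](O)[C@]1(C)CCC(=O)O1)C/C(C)=C/CCc1ccoc1 | target

**Step count and risks**

Total steps: 15. Longest linear sequence: 10 (steps 5, 6, 7, 9, 10, 11, 12, 13, 14, 15).

Steps most likely to fail:

Step 2 (proposed new method). The radical–polar crossover may not keep pace, so that the adduct radical is quenched by hydrogen transfer before the carbanion can acylate. The acceptor may also add with only modest facial selectivity next to a small methyl group. The fallback uses known chemistry in two stages and sets out from 3 and 4. The reductive olefin coupling is run under the established protic conditions (Fe(acac)3, PhSiH3, EtOH/ethylene glycol, 60 °C), which should stop at the open Giese adduct (4S,5S)-4,5-dimethyl-4-[2-(phenylsulfonyl)ethyl]-1,3-dioxolan-2-one F1. After isolation and removal of any cis isomer, F1 is treated with LiHMDS (2.2 equiv, THF, −78 to 0 °C), so that the sulfonyl carbanion is C-acylated by the carbonate in a Claisen-type acyl transfer. Acidic work-up returns the route at 5.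

Step 14. The ketone enolate may attack the lactone carbonyl intramolecularly (Claisen condensation) or undergo proton exchange and double alkylation before the allylic bromide is consumed. The fallback replaces the strong-base alkylation by a neutral palladium-catalysed allylation. Ketone 7 is converted into the silyl enol ether (S)-5-methyl-5-[1-(trimethylsilyloxy)ethenyl]oxolan-2-one F2 (TMSOTf, Et3N, CH2Cl2, 0 °C). Alcohol 22 is converted into (2E,4S,6E)-9-(furan-3-yl)-4-methoxy-2,6-dimethylnona-2,6-dien-1-yl methyl carbonate F3 (ClCO2Me, pyridine). Tsuji allylation of F2 with F3 (Pd2(dba)3·CHCl3, dppe, THF, 65 °C) should attack the less hindered terminus of the π-allyl complex and return the route at 24.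

Step 15. Hydride delivery may show poor facial selectivity if the α-acyloxy quaternary centre opposes the catalyst (mismatched pairing), or the hindered ketone may react slowly. The fallback gives up reagent control: 24 is reduced with NaBH4/CeCl3 (MeOH, −78 °C) to 25 together with its C1′ epimer (5S)-5-[(1S,4E,6S,8E)-11-(furan-3-yl)-1-hydroxy-6-methoxy-4,8-dimethylundeca-4,8-dien-1-yl]-5-methyloxolan-2-one F4. The diastereomers are separated by chromatography, and F4 is oxidised back to 24 with Dess–Martin periodinane and recycled, the wanted epimer being 25.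

Further compounds
F1 | step 2 | (4S,5S)-4,5-dimethyl-4-[2-(phenylsulfonyl)ethyl]-1,3-dioxolan-2-one | C[C@@H]1OC(=O)O[C@@]1(C)CCS(=O)(=O)c1ccccc1
F2 | step 14 | (S)-5-methyl-5-[1-(trimethylsilyloxy)ethenyl]oxolan-2-one | C=C(O[Si](C)(C)C)[C@]1(C)CCC(=O)O1
F3 | step 14 | (2E,4S,6E)-9-(furan-3-yl)-4-methoxy-2,6-dimethylnona-2,6-dien-1-yl methyl carbonate | CO[C@H](/C=C(\C)COC(=O)OC)C/C(C)=C/CCc1ccoc1
F4 | step 15 | (5S)-5-[(1S,4E,6S,8E)-11-(furan-3-yl)-1-hydroxy-6-methoxy-4,8-dimethylundeca-4,8-dien-1-yl]-5-methyloxolan-2-one | CO[C@H](/C=C(\C)CC[C@H](O)[C@]1(C)CCC(=O)O1)C/C(C)=C/CCc1ccoc1
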